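## Structural features

The target is a longipinane diester. The locants used throughout are C1 (ketone), C2=C3 (C3 carries a methyl), C4, C5, C6 (gem-dimethyl), C7 (O-methacryloyl), C8 (CH2), C9 (O-isobutyryl), C10 (quaternary, methyl) and C11.

The core is a single cyclobutane, C4–C5–C11–C10, and both of its diagonals are bridged. C4/C11 are joined on one face by the enone C3=C2–C1(=O), giving a verbenone-type bicyclo[3.1.1]heptenone. C5/C10 are joined on the other face by C6–C7–C8–C9, giving two seven-membered rings.

The four contiguous ring stereocentres (4R,5S,10R,11R) depend on each other geometrically. The real questions are therefore the absolute sense of the core and its relation to C7 (R) and C9 (R), which are trans to each other on the seven-membered ring.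

Both carbinol carbons are neopentylic (C7 next to C6, C9 next to C10). Seen from the four-carbon bridge, the core has a pseudo mirror plane through C5 and C10 that is broken only by the remote difference between C1=O and C3–CH3. Substrate control of C7 and C9 by the core cannot be counted on.

The fragile groups are these:
- the methacrylate, which is sensitive to radicals, hydrides and nucleophiles;
- the two different esters, which must not exchange;
- the strained ring next to the enone;
- any β-acyloxy ketone that would arise if C7 or C9 were oxidised.

The difficulty lies in the doubly bridged cyclobutane with quaternary C10. C1 and C9 are 1,4-related (dissonant) through C11–C10. A leaving group cannot sit on C10. An SN2 closure at C5 would be neopentylic.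

The key step exploits two facts. First, the fifteen skeletal carbons form one unbroken farnesane chain, C5–C4–C3–C2–C1–C11–C10–C9–C8–C7–C6. Second, C5 is the one cyclobutane carbon that carries only H beside its three carbon neighbours (C4, C11, C6). C5 can therefore start as a carboxyl carbon. As a ketene carbon it bonds to C11 while C4 bonds to C10, and as a cyclobutanone carbonyl it then accepts C6.

## Logic of the disconnections

**21 ⇒ 19 ⇒ 18 ⇒ 17.**
- Bonds cut: the C1=O π bond (back to the C1 carbinol) and the C7O–acyl bond. The C2=C3 alkene is moved out of conjugation to C3=CH2.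
- Reason: a C1 ketone next to a C5 ketone would be a strained, non-enolisable β-diketone open to cleavage. The methacrylate cannot pass radical steps. The C1 carbinol is needed earlier as the control element.
- Gain: the three most fragile features leave the plan.
- Demand: a neopentylic OH must be acylated, and oxidation and conjugation must run under mild, ester-safe conditions.

**17 ⇒ 15 ⇒ 14.**
- Bond cut: C5–C6, after oxygen is put back on C5.
- Reason: this is the most congested bond. A tertiary radical at C6 generated from a C6–C7 epoxide leaves the oxygen on C7 with its configuration intact, while C5 serves as a carbonyl acceptor.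
- Gain: both seven-membered rings open, the tricycle becomes a bicycle, and quaternary C6 and stereocentre C5 disappear.
- Demand: radical closure must outrun radical reduction, and the tertiary C5–OH must be removed beside a free secondary OH.

**14 ⇒ 13 ⇒ 12 ⇒ 11 (key).**
- Bonds cut: C5–C11 and C4–C10.
- Reason: these two bonds close the cyclobutane and the six-membered ring together and create quaternary C10. Electronically they are the bonds that a ketene and a trisubstituted alkene form in the crossed sense.
- Gain: a bicyclic compound with three new stereocentres falls back to an open chain whose stereocentres (C1, C7, C9) are all isolated carbinol-type centres.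
- In one sentence: a thermal crossed [2+2] inside 13, released from the open-chain acid 11.
- Demand: E geometry at C10=C11, one controlling stereocentre in the tether (C1), and survival of the epoxide, ester and silyl ether.

**11 ⇒ 10 ⇒ 9 ⇒ 8.**
- Bonds cut: the two C–O bonds of the epoxide, the C9O–acyl bond and the acid O–H (back to O–CH3).
- Reason: C7 is set by reagent control on the only electron-rich alkene, and the final C9 ester doubles as the protecting group.
- Gain: no protecting group is needed on C7 or C9.
- Demand: site selection among three trisubstituted alkenes, and hydrolysis of the methyl ester before the second ester is present.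

**8 ⇒ 7 ⇒ 6.**
- Bonds cut: C6=C7 (metathesis) and C8–C9 (allylation).
- Reason: a linear prenyl group cannot be added directly with reliable enantiocontrol, whereas allylboration followed by capping can.
- Gain: five carbons and stereocentre C9 are removed.
- Demand: reagent control at an α-branched enal.

**6 ⇒ 5 ⇒ 4.**
- Bonds cut: the C9=O bond (back to a methyl C–H) and O–Si.
- Reason: selenium dioxide oxidises precisely the methyl group trans to C1, which fixes the E geometry the key step needs.
- Gain: the chain is reduced to a C10 compound with one stereocentre.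
- Demand: selectivity for the C10=C11 alkene over the enoate.

**4 ⇒ 2 + 3, and 2 ⇒ 1.**
- Bond cut: C1–C2.
- Reason: a vinylogous aldol joins two C5 units, delivers the dienoate needed for ketene formation, and creates C1.
- Gain: two commercial isoprenoid C5 compounds.
- Demand: γ-selectivity and enantiocontrol by the catalyst.

## Other disconnections considered

**Alternative 1: retro-[2+2] between two alkenes (the first idea that comes to mind).** The cut is at C4–C10 and C5–C11, and the forward key step is an enone–alkene photocycloaddition. Because both diagonals of the cyclobutane are bridged, the two alkenes C4=C5 and C10=C11 lie in one ring. The precursor is therefore the eleven-membered humulene-type trienone A1, and the reaction is transannular.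
- A1 is harder to make than the target.
- The excited dienone should isomerise about its double bonds, which erases the alkene geometry that encodes the ring stereocentres.
- C4 and C11 are separated by three atoms, so initial five-membered ring formation (C4–C11) would favour the parallel adduct with the wrong connectivity.
- The facial sense would rest on macrocycle conformation only.
- The methacrylate is not photostable company.

The chosen plan keeps the idea of forming two bonds at once, but it uses polarisation and a short tether to enforce the crossed mode.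

**Alternative 2: cut C4–C10 only.** The forward key step is a 4-exo-tet alkylation in the hydrobenzocycloheptenone A2, with the C9-ketone enolate carbon C10 displacing bromide at C4.
- A fully substituted enolate carbon would have to attack a secondary allylic carbon flanked by the bulky C5.
- Loss of HBr towards a cross-conjugated dienone or phenol, SN2′ attack, and β-elimination of the C7 oxygen from the C9 ketone are all easier paths.
- A2 already carries five stereocentres on a 6/7 system, so the gain in simplicity is small.

The chosen step removes two rings and three stereocentres instead of one ring.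

**Alternative 3: keep the bicyclo[3.1.1]heptenone from the chiral pool.** The cuts are at C7–C8 (aldol closure of keto aldehyde A3) and then C5–C6 and C8–C9, which leads back to (1R,5R)-verbenone A4.
- This needs a tert-alkyl group on the cyclobutane CH2 and functionalisation of the methyl group anti to the enone.
- Both are unactivated C–H positions on the face remote from every functional group of A4, and no directing handle is available.
- The closing aldol would form C7 across the pseudo mirror plane without any bias.

The step count and the number of unprecedented C–H operations exceed those of the chosen plan. In the chosen plan each stereocentre has a named control element.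

Key step: step 10

Assumption: the locants C1–C11 defined above are used for all intermediates, open-chain ones included, and systematic chain locants appear only inside compound names. The sense of induction in steps 2, 5 and 9 follows the accepted empirical models of these reactions.

## Steps

Step 1
Reactants: 1 methyl 3-methylbut-2-enoate
Product: 2 tert-butyl[(1-methoxy-3-methylbuta-1,3-dien-1-yl)oxy]dimethylsilane
Conditions: LDA, THF, −78 °C; TBSCl, DMPU, −78 °C → rt
Reagents that add atoms: tert-butyldimethylsilyl chloride, CC(C)(C)[Si](C)(C)Cl
Why: Kinetic γ-deprotonation of the senecioate gives the extended lithium dienolate, which is silylated on oxygen; this is the standard preparation of a vinylogous silyl ketene acetal, and its ketene-acetal geometry has no consequence later.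

Step 2
Reactants: 2 tert-butyl[(1-methoxy-3-methylbuta-1,3-dien-1-yl)oxy]dimethylsilane; 3 3-methylbut-2-enal
Product: 4 methyl (2E,5S)-5-hydroxy-3,7-dimethylocta-2,6-dienoate
Conditions: SiCl4, chiral binaphthyldiamine-derived bisphosphoramide (5 mol %, enantiomer that opens the Si face), iPr2NEt (10 mol %), CH2Cl2, −78 °C; aqueous work-up
Reagents that add atoms: none
Why: Catalytic enantioselective vinylogous Mukaiyama aldol reaction: the chiral Lewis-base-bound silicon cation activates the enal and the dienolate reacts at its unhindered γ-carbon, forming C1–C2. Si-face attack sets (S)-C1, the stereocentre that later controls the whole core. The disubstituted β-carbon of 3 secures 1,2-addition.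

Step 3
Reactants: 4 methyl (2E,5S)-5-hydroxy-3,7-dimethylocta-2,6-dienoate
Product: 5 methyl (2E,5S)-5-[(tert-butyldimethylsilyl)oxy]-3,7-dimethylocta-2,6-dienoate
Conditions: TBSCl, imidazole, DMF, rt
Reagents that add atoms: tert-butyldimethylsilyl chloride, CC(C)(C)[Si](C)(C)Cl
Why: Standard silylation. The bulky ether blocks lactonisation of the later acid and is the group whose size enforces the allylic-strain bias in step 10.

Step 4
Reactants: 5 methyl (2E,5S)-5-[(tert-butyldimethylsilyl)oxy]-3,7-dimethylocta-2,6-dienoate
Product: 6 methyl (2E,5S,6E)-5-[(tert-butyldimethylsilyl)oxy]-3,7-dimethyl-8-oxoocta-2,6-dienoate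
Conditions: SeO2, 1,4-dioxane, 80 °C
Reagents that add atoms: selenium dioxide, O=[Se]=O
Why: Riley allylic oxidation (ene reaction, then [2,3]-shift) attacks the more electron-rich C10=C11 alkene at its more substituted end and oxidises the methyl group trans to C1, so the (E)-enal with C9 trans to C1 should result. The enoate alkene is too electron-poor, and C1–H sits at the less substituted alkene carbon.

Step 5
Reactants: 6 methyl (2E,5S,6E)-5-[(tert-butyldimethylsilyl)oxy]-3,7-dimethyl-8-oxoocta-2,6-dienoate
Product: 7 methyl (2E,5S,6E,8R)-5-[(tert-butyldimethylsilyl)oxy]-8-hydroxy-3,7-dimethylundeca-2,6,10-trienoate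
Conditions: (+)-Ipc2B(allyl) [from (−)-α-pinene], Et2O, −78 °C; NaOH, H2O2, 0 °C
Reagents that add atoms: (+)-B-allyldiisopinocampheylborane, C=CCB([C@H]1C[C@H]2C[C@@H]([C@@H]1C)C2(C)C)[C@H]1C[C@H]2C[C@@H]([C@@H]1C)C2(C)C
Why: Brown asymmetric allylboration through a closed chair transition state forms C8–C9. The reagent derived from (−)-α-pinene attacks the Re face of the enal and sets (R)-C9 under reagent control, because C1 is too remote to interfere.

Step 6
Reactants: 7 methyl (2E,5S,6E,8R)-5-[(tert-butyldimethylsilyl)oxy]-8-hydroxy-3,7-dimethylundeca-2,6,10-trienoate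
Product: 8 methyl (2E,5S,6E,8R)-5-[(tert-butyldimethylsilyl)oxy]-8-hydroxy-3,7,11-trimethyldodeca-2,6,10-trienoate
Conditions: second-generation Ru–NHC benzylidene catalyst (3 mol %), 2-methylbut-2-ene/CH2Cl2, 40 °C
Reagents that add atoms: 2-methylbut-2-ene, CC=C(C)C
Why: Olefin cross-metathesis of the terminal alkene with excess 2-methylbut-2-ene caps the chain as the trisubstituted C6=C7 alkene. The two trisubstituted alkenes already present are inert to the catalyst, and no small ring can form.

Step 7
Reactants: 8 methyl (2E,5S,6E,8R)-5-[(tert-butyldimethylsilyl)oxy]-8-hydroxy-3,7,11-trimethyldodeca-2,6,10-trienoate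
Product: 9 (2E,5S,6E,8R)-5-[(tert-butyldimethylsilyl)oxy]-8-hydroxy-3,7,11-trimethyldodeca-2,6,10-trienoic acid
Conditions: LiOH, THF/MeOH/H2O, 45 °C; then 1 M HCl to pH 4
Reagents that add atoms: lithium hydroxide, [Li+].[OH-]
Why: Plain saponification, placed here because the methyl ester is still the only ester in the molecule. The TBS ether and the alkenes tolerate hydroxide.

Step 8
Reactants: 9 (2E,5S,6E,8R)-5-[(tert-butyldimethylsilyl)oxy]-8-hydroxy-3,7,11-trimethyldodeca-2,6,10-trienoic acid
Product: 10 (2E,5S,6E,8R)-5-[(tert-butyldimethylsilyl)oxy]-3,7,11-trimethyl-8-(2-methylpropanoyloxy)dodeca-2,6,10-trienoic acid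
Conditions: isobutyric anhydride, Et3N, DMAP, CH2Cl2, rt; aqueous work-up
Reagents that add atoms: isobutyric anhydride, CC(C)C(=O)OC(=O)C(C)C
Why: DMAP-catalysed acylation installs the final C9 isobutyrate, which also serves as the protecting group for C9. The mixed anhydride formed at the acid is hydrolysed on work-up, and any positional shift of the C3=C4 alkene would lead to the same ketene in step 10.

Step 9
Reactants: 10 (2E,5S,6E,8R)-5-[(tert-butyldimethylsilyl)oxy]-3,7,11-trimethyl-8-(2-methylpropanoyloxy)dodeca-2,6,10-trienoic acid
Product: 11 (2E,5S,6E,8R,10R)-5-[(tert-butyldimethylsilyl)oxy]-10,11-epoxy-3,7,11-trimethyl-8-(2-methylpropanoyloxy)dodeca-2,6-dienoic acid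
Conditions: D-fructose-derived ketone catalyst (30 mol %), Oxone, K2CO3, Bu4NHSO4, MeCN–DMM/aq. borate–EDTA buffer, 0 °C; then pH 4–5, 0 °C
Reagents that add atoms: potassium peroxymonosulfate (Oxone), [K+].[O-]S(=O)(=O)OO
Why: Shi asymmetric epoxidation. The electrophilic dioxirane selects the most electron-rich alkene C6=C7, since C10=C11 is hindered and flanked by two allylic C–O bonds and C3=C4 is conjugated. The spiro transition state of the D-series ketone gives the (R)-configured CH carbon, as it does for trans and trisubstituted alkenes, which sets (7R).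

Step 10
Reactants: 11 (2E,5S,6E,8R,10R)-5-[(tert-butyldimethylsilyl)oxy]-10,11-epoxy-3,7,11-trimethyl-8-(2-methylpropanoyloxy)dodeca-2,6-dienoic acid
Product: 14 bicyclic cyclobutanone 4-(TBSO)-7-methyl-2-methylidene-7-[(1R)-2-[(2R)-3,3-dimethyloxiran-2-yl]-1-(2-methylpropanoyloxy)ethyl]bicyclo[3.1.1]heptan-6-one (C5 = C6 of the bicycle; C10 = C7), via acid chloride 12 (not isolated), via vinylketene 13 (not isolated)
Conditions: 1-chloro-N,N,2-trimethylprop-1-en-1-amine, CH2Cl2, 0 °C; then syringe-pump addition to Et3N in toluene, 110 °C, high dilution
Reagents that add atoms: none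
Why: The acid is converted without HCl into 12, and Et3N removes HCl in a 1,4-sense through the C3 methyl group (the γ-hydrogens cis to the acyl group) to give 13, which slow addition keeps dilute so that ring closure competes with dimerisation. The closest known reaction type is the intramolecular [2+2] cycloaddition of vinylketenes generated from 3-methylalka-2,6-dienoyl chlorides, which gives 2-methylidenebicyclo[3.1.1]heptan-6-ones. The cycloaddition is concerted but strongly asynchronous: the electrophilic ketene carbon C5 bonds first to C11, the less substituted alkene carbon, positive charge builds up on tertiary C10, and the ketene α-carbon C4 collapses onto C10. This polarisation and the three-atom tether C3–C2–C1 enforce the crossed mode: the leading C5–C11 bond closes the six-membered ring C5–C4–C3–C2–C1–C11 and the C4–C10 bond closes the cyclobutane C4–C5–C11–C10, whereas the parallel mode would place the charge on secondary C11. The alkene reacts suprafacially, so its E geometry puts the C10 methyl cis to C1 and the C9 chain on the opposite cyclobutane face beside the new C5 carbonyl, which sets C10 relative to C11; C4 follows from the tether because a bicyclo[3.1.1]heptane can only be cis-bridged. The absolute sense is relayed from C1: allylic 1,3-strain with the C10 methyl (cis to C1) leaves only the rotamer in which C1–H and C2 flank the alkene and the bulky OTBS group points away, so the tethered ketene reaches one alkene face and (1S) gives the C4/C10/C11 configuration of 21 with OTBS on the C5 side. In this rotamer the C1–O bond lies near the nodal plane of the alkene π system, which limits its deactivating effect, and the freely rotating C9 stereocentre is not expected to override the tether-bound C1. Chemoselectivity against the epoxide and the ester rests on ring size (any reaction of the ketene with the remote groups would need a ten-membered or larger transition state) and on HCl-free activation with a poorly soluble ammonium salt.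

Step 11
Reactants: 14 bicyclic cyclobutanone (as in step 10)
Product: 15 tricyclic diol (1S,7R,9R)-1-(TBSO)-5,7-dihydroxy-3-methylidenelongipinan-9-yl 2-methylpropanoate (5-OH on the outer face; C4 C10 C11 as in 21)
Conditions: Cp2TiCl2 (20 mol %), Mn, 2,4,6-collidine·HCl, THF, rt, slow addition of 14
Reagents that add atoms: none
Why: Titanocene(III)-catalysed reductive epoxide opening gives the more substituted (tertiary) C6 radical and leaves C7–O–Ti with (7R) untouched; addition of such radicals to titanium-bound ketones is a known cyclisation type that also gives cyclobutanols. The chain stands axial on C10, only about 2.1–2.2 Å across the ring from C5, so the formal 7-exo closure has roughly the entropy of a six-ring closure and releases carbonyl strain. C6 can reach C5 only from the chain side, so OH ends on the outer position.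

Step 12
Reactants: 15 tricyclic diol (as in step 11)
Product: 17 (1S,5S,7R,9R)-1-(TBSO)-7-hydroxy-3-methylidenelongipinan-9-yl 2-methylpropanoate, via triethylsilyl ether 16 (not isolated)
Conditions: Cp*TiCl3 (10 mol %), Zn, Et3SiCl, PhSiH3, THF, 60 °C; then citric acid, MeOH, rt
Reagents that add atoms: none
Why: Titanium-catalysed radical dehydroxylation of tertiary alcohols: homolysis of the Ti(III) alkoxide gives the tertiary C5 radical, which takes H from the silane, while the secondary C7–OH is only silylated (16) and is released on work-up. C6 is locked in the inner position, so hydrogen can only enter the outer position, which gives (5S). Elimination is excluded because C4 and C11 are bridgeheads and C6 is quaternary.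

Step 13
Reactants: 17 (1S,5S,7R,9R)-1-(TBSO)-7-hydroxy-3-methylidenelongipinan-9-yl 2-methylpropanoate
Product: 18 (1S,5S,7R,9R)-1-(TBSO)-7-(2-methylprop-2-enoyloxy)-3-methylidenelongipinan-9-yl 2-methylpropanoate
Conditions: methacrylic anhydride, Et3N, DMAP, BHT (trace), CH2Cl2, rt
Reagents that add atoms: methacrylic anhydride, C=C(C)C(=O)OC(=O)C(C)=C
Why: DMAP-catalysed acylation of the only free hydroxyl group, placed after the last radical step. The trans arrangement of O7 and O9 on the ring disfavours acyl migration.

Step 14
Reactants: 18 (1S,5S,7R,9R)-1-(TBSO)-7-(2-methylprop-2-enoyloxy)-3-methylidenelongipinan-9-yl 2-methylpropanoate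
Product: 19 (1S,5S,7R,9R)-1-hydroxy-7-(2-methylprop-2-enoyloxy)-3-methylidenelongipinan-9-yl 2-methylpropanoate
Conditions: HF·pyridine, pyridine/THF, 0 °C → rt
Reagents that add atoms: none
Why: Buffered fluoride desilylation spares both esters and avoids the basic fluoride sources that could add to the methacrylate. A possible shift of the exocyclic alkene into the ring would be harmless because both isomers give 21.

Step 15
Reactants: 19 (1S,5S,7R,9R)-1-hydroxy-7-(2-methylprop-2-enoyloxy)-3-methylidenelongipinan-9-yl 2-methylpropanoate
Product: 21 (4R,5S,7R,9R,10R,11R)-7-(2-methylprop-2-enoyloxy)-9-(2-methylpropanoyloxy)longipin-2-en-1-one (target CNP0214356.1), via deconjugated enone 20 (not isolated)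
Conditions: DMP, NaHCO3, CH2Cl2, rt; then DBU (0.2 equiv), rt
Reagents that add atoms: none
Why: Dess–Martin oxidation destroys the relay stereocentre C1 and gives the β,γ-unsaturated ketone 20. Its doubly activated C2–H is removed by catalytic DBU, and reprotonation at the exocyclic carbon gives the conjugated, trisubstituted enone. C11 is a bridgehead and cannot enolise, so no stereocentre is at risk.

## Compound list

1 | methyl 3-methylbut-2-enoate | COC(=O)C=C(C)C | starting material
2 | tert-butyl[(1-methoxy-3-methylbuta-1,3-dien-1-yl)oxy]dimethylsilane (ketene-acetal geometry undefined, of no consequence) | C=C(C)C=C(OC)O[Si](C)(C)C(C)(C)C | intermediate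
3 | 3-methylbut-2-enal | CC(C)=CC=O | starting material
4 | methyl (2E,5S)-5-hydroxy-3,7-dimethylocta-2,6-dienoate | CC(C)=C[C@@H](O)C/C(C)=C/C(=O)OC | intermediate
5 | methyl (2E,5S)-5-[(tert-butyldimethylsilyl)oxy]-3,7-dimethylocta-2,6-dienoate | CC(C)=C[C@@H](O[Si](C)(C)C(C)(C)C)C/C(C)=C/C(=O)OC | intermediate
6 | methyl (2E,5S,6E)-5-[(tert-butyldimethylsilyl)oxy]-3,7-dimethyl-8-oxoocta-2,6-dienoate | O=C/C(C)=C/[C@@H](O[Si](C)(C)C(C)(C)C)C/C(C)=C/C(=O)OC | intermediate
7 | methyl (2E,5S,6E,8R)-5-[(tert-butyldimethylsilyl)oxy]-8-hydroxy-3,7-dimethylundeca-2,6,10-trienoate | C=CC[C@@H](O)/C(C)=C/[C@@H](O[Si](C)(C)C(C)(C)C)C/C(C)=C/C(=O)OC | intermediate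
8 | methyl (2E,5S,6E,8R)-5-[(tert-butyldimethylsilyl)oxy]-8-hydroxy-3,7,11-trimethyldodeca-2,6,10-trienoate | CC(C)=CC[C@@H](O)/C(C)=C/[C@@H](O[Si](C)(C)C(C)(C)C)C/C(C)=C/C(=O)OC | intermediate
9 | (2E,5S,6E,8R)-5-[(tert-butyldimethylsilyl)oxy]-8-hydroxy-3,7,11-trimethyldodeca-2,6,10-trienoic acid | CC(C)=CC[C@@H](O)/C(C)=C/[C@@H](O[Si](C)(C)C(C)(C)C)C/C(C)=C/C(=O)O | intermediate
10 | (2E,5S,6E,8R)-5-[(tert-butyldimethylsilyl)oxy]-3,7,11-trimethyl-8-(2-methylpropanoyloxy)dodeca-2,6,10-trienoic acid | CC(C)=CC[C@@H](OC(=O)C(C)C)/C(C)=C/[C@@H](O[Si](C)(C)C(C)(C)C)C/C(C)=C/C(=O)O | intermediate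
11 | (2E,5S,6E,8R,10R)-5-[(tert-butyldimethylsilyl)oxy]-10,11-epoxy-3,7,11-trimethyl-8-(2-methylpropanoyloxy)dodeca-2,6-dienoic acid | CC1(C)O[C@@H]1C[C@@H](OC(=O)C(C)C)/C(C)=C/[C@@H](O[Si](C)(C)C(C)(C)C)C/C(C)=C/C(=O)O | intermediate
12 | acid chloride of 11 | CC1(C)O[C@@H]1C[C@@H](OC(=O)C(C)C)/C(C)=C/[C@@H](O[Si](C)(C)C(C)(C)C)C/C(C)=C/C(=O)Cl | intermediate
13 | vinylketene from 12 (O=C5=C4H–C3(=CH2)–C2H2–, rest of the chain as in 11) | CC1(C)O[C@@H]1C[C@@H](OC(=O)C(C)C)/C(C)=C/[C@@H](O[Si](C)(C)C(C)(C)C)CC(=C)C=C=O | intermediate
14 | 4-(TBSO)-7-methyl-2-methylidene-7-[(1R)-2-[(2R)-3,3-dimethyloxiran-2-yl]-1-(2-methylpropanoyloxy)ethyl]bicyclo[3.1.1]heptan-6-one; side chain anti to the three-carbon bridge, OTBS on the carbonyl side | CC1(C)O[C@@H]1C[C@@H](OC(=O)C(C)C)[C@@]2(C)[C@@H]3[C@@H](O[Si](C)(C)C(C)(C)C)CC(=C)[C@H]2C3=O | intermediate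
15 | (1S,7R,9R)-1-(TBSO)-5,7-dihydroxy-3-methylidenelongipinan-9-yl 2-methylpropanoate | O[C@@H]1C[C@@H](OC(=O)C(C)C)[C@@]2(C)[C@@H]3[C@@H](O[Si](C)(C)C(C)(C)C)CC(=C)[C@H]2[C@]3(O)C1(C)C | intermediate
16 | 7-O-triethylsilyl ether of 17 | CC[Si](CC)(CC)O[C@@H]1C[C@@H](OC(=O)C(C)C)[C@@]2(C)[C@@H]3[C@@H](O[Si](C)(C)C(C)(C)C)CC(=C)[C@H]2[C@@H]3C1(C)C | intermediate
17 | (1S,5S,7R,9R)-1-(TBSO)-7-hydroxy-3-methylidenelongipinan-9-yl 2-methylpropanoate | O[C@@H]1C[C@@H](OC(=O)C(C)C)[C@@]2(C)[C@@H]3[C@@H](O[Si](C)(C)C(C)(C)C)CC(=C)[C@H]2[C@@H]3C1(C)C | intermediate
18 | (1S,5S,7R,9R)-1-(TBSO)-7-(2-methylprop-2-enoyloxy)-3-methylidenelongipinan-9-yl 2-methylpropanoate | C=C(C)C(=O)O[C@@H]1C[C@@H](OC(=O)C(C)C)[C@@]2(C)[C@@H]3[C@@H](O[Si](C)(C)C(C)(C)C)CC(=C)[C@H]2[C@@H]3C1(C)C | intermediate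
19 | (1S,5S,7R,9R)-1-hydroxy-7-(2-methylprop-2-enoyloxy)-3-methylidenelongipinan-9-yl 2-methylpropanoate | C=C(C)C(=O)O[C@@H]1C[C@@H](OC(=O)C(C)C)[C@@]2(C)[C@@H]3[C@@H](O)CC(=C)[C@H]2[C@@H]3C1(C)C | intermediate
20 | 7-(2-methylprop-2-enoyloxy)-9-(2-methylpropanoyloxy)-3-methylidenelongipinan-1-one | C=C(C)C(=O)O[C@@H]1C[C@@H](OC(=O)C(C)C)[C@@]2(C)[C@@H]3C(=O)CC(=C)[C@H]2[C@@H]3C1(C)C | intermediate
21 | (4R,5S,7R,9R,10R,11R)-7-(2-methylprop-2-enoyloxy)-9-(2-methylpropanoyloxy)longipin-2-en-1-one | C=C(C)C(=O)O[C@@H]1C[C@@H](OC(=O)C(C)C)[C@@]2(C)[C@@H]3C(=O)C=C(C)[C@H]2[C@@H]3C1(C)C | target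

## Step count and least certain steps

Total step count: 15. Longest linear sequence: 15 steps (1 → 21). Compound 3 enters in step 2.

**Step 10 (key step).**
- Risk: the most likely failure is a cycloaddition that is too slow. The alkene is trisubstituted, but it carries two allylic C–O bonds and a branched C9. Ketene dimerisation or oligomerisation, re-addition of HCl with positional isomerisation, and opening of the epoxide by the ammonium chloride at 110 °C could all overtake ring closure. A second risk is erosion of the facial bias if the minor C1 rotamer reacts.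
- Fallback (from 10 to 14): the fallback sets out from 10, which has no epoxide yet. The acid is coupled with pyrrolidine to give the pyrrolidine amide F1. Tf2O and 2,4,6-collidine convert F1, by O-triflation and γ-deprotonation, into the vinylketeniminium triflate F2. F2 is a much stronger electrophile than 13 and should close at or below 80 °C to the cyclobutaniminium triflate F3. Aqueous hydrolysis gives the prenyl-substituted cyclobutanone F4. The Shi epoxidation is then run on F4, where trisubstituted C6=C7 competes with the hindered 1,1-disubstituted C3 methylidene. Contact time is kept short to spare the shielded cyclobutanone. The route is rejoined at 14.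

**Step 11.**
- Risk: the tertiary radical may be trapped by titanium(III) before it cyclises, with subsequent loss of a β-hydrogen (net isomerisation of the epoxide to an allylic alcohol). If oxygen-centred radical character develops at C5, the C4–C5 bond may fragment, since that releases ring strain and gives an allyl-stabilised radical.
- Fallback (from 14 to 17): the fallback replaces the oxygen acceptor by a traceless nitrogen acceptor and the titanium chemistry by a tin hydride chain. From 14, Me3SiBr followed by mild hydrolysis opens the epoxide at its tertiary carbon to give the bromohydrin F5. Condensation of the C5 ketone with 1-amino-2-phenylaziridine gives the N-aziridinylimine F6. With Bu3SnH and AIBN in refluxing benzene, the C6 radical adds to C5=N. The aminyl radical then expels styrene and N2, and the resulting C5 radical takes hydrogen from the stannane. The route is rejoined directly at 17, bypassing 15 and step 12.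

**Step 12.**
- Risk: C–O homolysis may be slow or incomplete. The alkoxide must form at a very congested carbon, and a cyclobutyl tertiary radical is less stabilised than an ordinary one. Simple silylation of the tertiary hydroxyl may compete.
- Fallback (from 15 to 16): this is the classical Barton–McCombie sequence. From 15, Et3SiCl and imidazole protect the secondary hydroxyl to give the mono-silyl ether F7. NaHMDS, CS2 and MeI give the tertiary S-methyl xanthate F8, which cannot undergo Chugaev elimination because no syn β-hydrogen leads to an allowed alkene. Bu3SnH and AIBN then deliver 16, which is desilylated at O7 to 17 as in the main route.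

**Step 9.**
- Risk: poor conversion of the amphiphilic carboxylate in the biphasic medium, partial oxidation at C10=C11, and acid-induced opening of the epoxide during the acidification.
- Fallback (from 8 to 11): the fallback moves the epoxidation to a neutral substrate and changes the way the acid is released. From 8, acylation with isobutyric anhydride gives the diester F9. Shi epoxidation gives the epoxy methyl ester F10. Me3SnOH in 1,2-dichloroethane at 80 °C cleaves the unhindered methyl ester in preference to the hindered secondary isobutyrate. The route is rejoined at 11, and steps 7–9 are replaced.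

## Further compounds

F1 | step 10 | pyrrolidine amide of 10 | CC(C)=CC[C@@H](OC(=O)C(C)C)/C(C)=C/[C@@H](O[Si](C)(C)C(C)(C)C)C/C(C)=C/C(=O)N1CCCC1
F2 | step 10 | vinylketeniminium triflate from F1 | CC(C)=CC[C@@H](OC(=O)C(C)C)/C(C)=C/[C@@H](O[Si](C)(C)C(C)(C)C)CC(=C)C=C=[N+]1CCCC1.[O-]S(=O)(=O)C(F)(F)F
F3 | step 10 | cyclobutaniminium triflate (bicyclic [2+2] adduct of F2) | CC(C)=CC[C@@H](OC(=O)C(C)C)[C@@]1(C)[C@@H]2[C@@H](O[Si](C)(C)C(C)(C)C)CC(=C)[C@H]1C2=[N+]1CCCC1.[O-]S(=O)(=O)C(F)(F)F
F4 | step 10 | 4-(TBSO)-7-methyl-2-methylidene-7-[(1R)-4-methyl-1-(2-methylpropanoyloxy)pent-3-enyl]bicyclo[3.1.1]heptan-6-one | CC(C)=CC[C@@H](OC(=O)C(C)C)[C@@]1(C)[C@@H]2[C@@H](O[Si](C)(C)C(C)(C)C)CC(=C)[C@H]1C2=O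
F5 | step 11 | bromohydrin of 14 (C6–Br tertiary, (7R)-OH) | CC(C)(Br)[C@H](O)C[C@@H](OC(=O)C(C)C)[C@@]1(C)[C@@H]2[C@@H](O[Si](C)(C)C(C)(C)C)CC(=C)[C@H]1C2=O
F6 | step 11 | N-(2-phenylaziridin-1-yl)imine of F5 at C5 | CC(C)(Br)[C@H](O)C[C@@H](OC(=O)C(C)C)[C@@]1(C)[C@@H]2[C@@H](O[Si](C)(C)C(C)(C)C)CC(=C)[C@H]1C2=NN1CC1c1ccccc1
F7 | step 12 | 7-O-triethylsilyl ether of 15 | CC[Si](CC)(CC)O[C@@H]1C[C@@H](OC(=O)C(C)C)[C@@]2(C)[C@@H]3[C@@H](O[Si](C)(C)C(C)(C)C)CC(=C)[C@H]2[C@]3(O)C1(C)C
F8 | step 12 | 5-O-(methylsulfanyl)thiocarbonyl derivative (S-methyl xanthate) of F7 | CC[Si](CC)(CC)O[C@@H]1C[C@@H](OC(=O)C(C)C)[C@@]2(C)[C@@H]3[C@@H](O[Si](C)(C)C(C)(C)C)CC(=C)[C@H]2[C@]3(OC(=S)SC)C1(C)C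
F9 | step 9 | methyl ester of 10 | CC(C)=CC[C@@H](OC(=O)C(C)C)/C(C)=C/[C@@H](O[Si](C)(C)C(C)(C)C)C/C(C)=C/C(=O)OC
F10 | step 9 | methyl ester of 11 | CC1(C)O[C@@H]1C[C@@H](OC(=O)C(C)C)/C(C)=C/[C@@H](O[Si](C)(C)C(C)(C)C)C/C(C)=C/C(=O)OC
A1 | alternative 1 | (2Z,4E,7R,9R,10E)-3,6,6,10-tetramethyl-7-(2-methylprop-2-enoyloxy)-9-(2-methylpropanoyloxy)cycloundeca-2,4,10-trien-1-one | O=C1/C=C(C)\C=C\C(C)(C)[C@H](OC(=O)C(C)=C)C[C@@H](OC(=O)C(C)C)/C(C)=C/1
A2 | alternative 2 | 4-bromo-7-(TBSO)-3,6,6,10-tetramethyl-bicyclo[5.4.0]undec-2-ene-1,9-dione (target locants, rings fused at C5–C11, C10 epimerisable) | O=C1C=C(C)[C@@H](Br)[C@H]2[C@@H]1C(C)C(=O)C[C@@H](O[Si](C)(C)C(C)(C)C)C2(C)C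
A3 | alternative 3 | 6-acetyl-4,6-dimethyl-7-(2-methyl-1-oxopropan-2-yl)bicyclo[3.1.1]hept-3-en-2-one (C10 acetyl and C5 side chain both anti to the enone bridge) | CC(=O)[C@@]1(C)[C@@H]2C(=O)C=C(C)[C@H]1[C@@H]2C(C)(C)C=O
A4 | alternative 3 | (1R,5R)-verbenone | CC1(C)[C@@H]2C(=O)C=C(C)[C@H]1C2
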